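## Structural features

The target is a flavone: a benzo ring (ring A) fused through C4a–C8a to a 4-pyranone (ring C), which carries a para-substituted phenyl ring (ring B) on C2. Ring C bears a methyl ether on C3. Ring A bears a free hydroxyl on C5, hydrogen-bonded to the C4 carbonyl, and a methyl ether on C7. Ring B bears a 3-methylbut-2-enyl (prenyl) ether on C4'. There is no stereocentre and no configurable double bond, so the problem is one of regiochemistry: four oxygens in three states (free 5-OH, 3- and 7-OMe, 4'-O-prenyl) must be placed without a late selective dealkylation. The fragile parts are the prenyl ether, whose electron-rich alkene and allylic C–O bond do not tolerate electrophilic halogen, strong protic acid or silyl triflates, and C2 of the pyranone, which hard nucleophiles attack with ring opening. The real difficulty is to deliver ring A with C5 and C7 already differentiated while ring C and its 3-OMe are in place. The key step uses the 1,3-relationship of C5–OH and C7–OMe on a ring whose C4a–C8a edge is the C5=C6 bond of a monocyclic 4-pyranone. The four carbons C5–C8 with both oxygens can come from one 1,1,3-trioxygenated butadiene, and a bromine on the pyranone carbon that becomes C4a supplies the oxidation level for aromatisation.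

## Logic of the disconnections

19 ⇒ 16 + 17. The O4'–CH2 bond of the allylic ether is cut last in the backward sense, so that it is formed last. The alkene and the acid-labile allyl aryl ether would not survive electrophilic bromine, trifluoroacetic acid or a silyl triflate earlier in the route. The gain is that 16 carries a robust silyl ether through all of these. The forward step must alkylate O4' only; this relies on the hydrogen bond that holds the 5-OH and on releasing the phenoxide 18 site-specifically from the Si–O bond.

16 ⇒ 9 + 12. The bonds C4a–C5 and C8–C8a are cut, which removes ring A entirely. The bicyclic flavone is reduced to a monocyclic pyranone and a four-carbon diene that already carries the 5-O/7-O pattern in differentiated form. The forward step demands that the C5=C6 bond of 9 accepts the diene with one orientation (via 13 and 14) and that the adduct loses HBr and methanol to give 15 and then 16.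

12 ⇒ 10. The O–Si bond is cut. The diene is one step from a commercial vinylogous ester, via 11. The forward step demands γ-deprotonation and silylation on oxygen under kinetic control.

9 ⇒ 8. The C5–Br bond is cut. The halogen is introduced on the finished heterocycle, where C5 is the only nucleophilic CH carbon. The forward step demands that the electrophile chooses C5 over the silyloxyarene.

8 ⇒ 4 + 5. The bonds C3–C4 and O1–C6 of the pyranone are cut. This gives an α-methoxy aryl ketone and a three-carbon acyl unit with a β-leaving group, and builds the ring in one operation via 6 and 7. The forward step demands C- over O-acylation and 6-endo closure by the enol oxygen of the aryl ketone.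

4 ⇒ 1 + 2. The aryl–carbonyl bond is cut. The α-methoxy ketone then arises in one step, via 3, with the phenol already masked. The forward step demands single addition to the amide, which the chelated tetrahedral adduct secures.

## Other disconnections considered

Alternative 1: The cut is C4a–C5 inside ring A, made on an open polyketide chain. Mg(OMe)2 in methanol would open the 4-hydroxy-2-pyrone A1 to the 3,5,7-triketo ester A2, whose C6 methylene would attack the ester carbonyl (Claisen folding) to give the α-methoxychalcone A3.
- In favour: the folding follows a biosynthetic pattern, needs no protecting group, tolerates the prenyl ether from the first step, and creates all of ring A from acyclic carbons. On protecting-group economy it is better than the chosen plan.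
- Against: A2 can also fold by aldol closure (C2 onto the C7 carbonyl) to a resorcylate, so the folding mode must be steered by the magnesium chelate. The α-methoxy enone is a Michael acceptor for methoxide. A3 is still two operations from the target: ring C must be closed oxidatively (O1–C2) in the presence of the prenyl alkene and free phenols, and the three ring-A hydroxyls emerge undifferentiated, so the 7-oxygen needs a selective methylation.
- Comparison: on structure the chosen plan is ahead, since 16 leaves step 5 with ring C complete and 5-OH/7-OMe distinguished. On mechanism the Claisen folding rests on a known type of polyketide cyclisation and is the equal or the better of step 5, which has no direct precedent. On step economy the two are about equal, because A1 itself needs a pyrone dianion acylation and an aryl enoate synthesis.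

Alternative 2: The cut is O1–C8a of ring C. With K2CO3 in dimethylformamide the enolate oxygen of the 1,3-diketone A4 would displace one of two equivalent ortho fluorides (intramolecular SNAr) to give the 5-fluoroflavone A5.
- In favour: SNAr closure of ortho-fluoroaryl 1,3-diketones to chromones is established, the symmetry of the difluoroarene removes any regiochemical question, the mild base tolerates the prenyl ether, and the assembly is convergent. On precedent and on tolerance of the prenyl group it is better than the chosen plan.
- Against: A5 carries fluorine where the target carries OH, so a second SNAr with an oxygen nucleophile is needed at C5. Hydroxide may add to C2 and open ring C, and a masked hydroxide unveiled by hydrogenolysis would endanger the prenyl alkene, so the choice of nucleophile is narrow.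
- Comparison: on structure the chosen plan delivers the free chelated 5-OH directly, whereas A5 postpones that problem. On mechanism the alternative is the safer of the two. On step economy they are about equal.

Alternative 3: The cut is C4–C4a. The acrylic acid A6, activated as its mixed anhydride with trifluoroacetic anhydride, would acylate an ortho carbon of its own 3,5-dimethoxyphenoxy ring (intramolecular Friedel–Crafts acylation) to give the trimethoxyflavone A7.
- In favour: the arene is strongly activated at the carbon that must react, its two ortho positions are equivalent, and acid-mediated closures onto phloroglucinol-type rings are well established. In electronic match and precedent it is better than step 5.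
- Against: the acid conditions exclude a prenyl ether, hence the benzyl group. A6 is a tetrasubstituted alkene whose acid and aryloxy groups must be cis. A7 still needs three operations: chelation-controlled cleavage of the 5-OMe in the presence of the 3-OMe (which also flanks the carbonyl), debenzylation, and prenylation.
- Comparison: on structure the chosen plan is ahead, because it never makes a 5-O-methyl ether that must be removed. On mechanism the alternative is ahead. On step economy the chosen plan is shorter after the key step (one operation against three).

Key step: step 5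

Assumption: the ketene acetal double bond of 12 is written as (1E); either geometric isomer, or a mixture, should give the same flavone, because that carbon ends as the sp2 carbon C5.
Assumption: 1, 2, 5, 10 and 17 are taken as commercially available; the connectivity of 9, 12 and 16 was checked against the bonds formed in step 5 (CH2 terminus of 12 to C6 of 9, ketene acetal carbon to C5 of 9) and needed no correction.

## Route

Step 1
Reactants: 1 (4-bromophenoxy)(tert-butyl)dimethylsilane; 2 N,2-dimethoxy-N-methylacetamide
Product: 4 1-[4-(tert-butyldimethylsilyloxy)phenyl]-2-methoxyethan-1-one, via arylmagnesium bromide 3 (not isolated)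
Conditions: Mg, I2 (cat.), THF, 50 °C; then 2, THF, 0 °C; 1 M HCl, 0 °C
Reagents that add atoms: none
Why: Weinreb ketone synthesis: Grignard reagent 3 adds once to amide 2 and the magnesium chelate of the tetrahedral adduct, reinforced by the α-methoxy oxygen, holds until the acidic quench, so no tertiary alcohol should form; the aryl silyl ether tolerates magnesium insertion. This opening avoids a methoxide displacement on a 4-hydroxyphenacyl bromide, where phenoxide self-alkylation and epoxy-ether formation would compete.

Step 2
Reactants: 4 1-[4-(tert-butyldimethylsilyloxy)phenyl]-2-methoxyethan-1-one; 5 (2E)-3-ethoxyprop-2-enoyl chloride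
Product: 8 2-[4-(tert-butyldimethylsilyloxy)phenyl]-3-methoxy-4H-pyran-4-one, via lithium enolate 6 (not isolated), via ethoxyvinyl diketone 7 (not isolated)
Conditions: LiN(SiMe3)2 (2.1 equiv), THF–toluene, −78 °C; 5, −78 → 0 °C; then CF3CO2H, CH2Cl2, rt
Reagents that add atoms: none
Why: Claisen-type C-acylation of the chelated lithium (Z)-enolate 6 by the acid chloride (the second equivalent of base takes up the more acidic diketone 7), then acid-catalysed 6-endo conjugate addition of the aryl-ketone enol oxygen to the β-ethoxy enone with loss of ethanol; this is the established 4-pyranone synthesis from ketone enolates and β-alkoxyacryloyl chlorides. The aryl silyl ether should be stable to anhydrous CF3CO2H for the short reaction time.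

Step 3
Reactants: 8 2-[4-(tert-butyldimethylsilyloxy)phenyl]-3-methoxy-4H-pyran-4-one
Product: 9 5-bromo-2-[4-(tert-butyldimethylsilyloxy)phenyl]-3-methoxy-4H-pyran-4-one
Conditions: NBS (1.05 equiv), MeCN, 0 °C → rt, dark
Reagents that add atoms: N-bromosuccinimide, O=C1CCC(=O)N1Br
Why: Electrophilic α-bromination of a vinylogous ester: C5 is the only CH carbon that is β to the ring oxygen and α to the carbonyl (C6 is electrophilic, C2 and C3 are substituted), and the silyloxyphenyl ring is deactivated by conjugation with C2, so substitution should occur at C5; 8 has no enolisable position.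

Step 4
Reactants: 10 methyl (2E)-3-methoxybut-2-enoate
Product: 12 (1E)-1,3-dimethoxy-1-(trimethylsilyloxy)buta-1,3-diene, via lithium dienolate 11 (not isolated)
Conditions: LiN(i-Pr)2, THF, −78 °C; Me3SiCl, −78 °C → rt; pentane, filtration, distillation
Reagents that add atoms: chlorotrimethylsilane, C[Si](C)(C)Cl
Why: Kinetic γ-deprotonation of the vinylogous ester gives the extended lithium enolate 11, which the silyl chloride traps on oxygen (standard formation of a vinylketene silyl acetal); the moisture-sensitive diene is used directly.

Step 5
Reactants: 9 5-bromo-2-[4-(tert-butyldimethylsilyloxy)phenyl]-3-methoxy-4H-pyran-4-one; 12 (1E)-1,3-dimethoxy-1-(trimethylsilyloxy)buta-1,3-diene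
Product: 16 4'-(tert-butyldimethylsilyloxy)-5-hydroxy-3,7-dimethoxyflavone, via silyloxypyrylium triflate 13 (not isolated), via bromo ketal cycloadduct 14 (not isolated), via 5-O-trimethylsilyl flavone 15 (not isolated)
Conditions: Me3SiOTf (1.2 equiv), CH2Cl2, −78 → 0 °C; then 12 (2.5 equiv), −78 → 0 °C; then Et3N (4 equiv), 0 °C → rt; 1 M HCl–THF, 0 °C
Reagents that add atoms: none
Why: Proposed new method: Me3SiOTf silylates the pyranone carbonyl of 9 to the 4-silyloxypyrylium ion 13, the CH2 terminus of 12 adds to its unsubstituted C6 (vinylogous Mukaiyama–Michael addition, forming C8–C8a), and the silyl enol ether carbon C5 then attacks the dioxocarbenium carbon left from the ketene acetal (forming C4a–C5), which releases Me3SiOTf and gives 14; a concerted Diels–Alder transition state would lead to the same adduct. The closest known reaction types are the Diels–Alder–aromatisation of 1,1,3-trioxygenated butadienes with halogenated quinones and the cyclohexene annulation of 4-silyloxybenzopyrylium salts with silyloxydienes, whereas a monocyclic 5-bromo-4-pyranone has not been used as the two-carbon partner. Ring A is closed in a (4+2) mode, four carbons from 12 and the C5–C6 pair of 9, the second bond forming by six-membered closure of an enol ether onto a tethered cation. The ring-fusion stereocentres and the ketal carbon of 14 are transient and are erased on aromatisation, so no stereocontrol is required. The step needs site selectivity for C6 over C2, which the fully substituted, donor-conjugated C2=C3 bond secures, and it needs the nucleophilic diene terminus to bond to the bromine-free carbon, which follows from the polarisation of the vinylogous ester and of the pyrylium ion. Ionisation of the mixed ketal with loss of methanol, followed by removal of HBr across C4a–C8a by Et3N, should aromatise ring A to the silyl ether 15, the bromine supplying the oxidation level. Brief cold aqueous acid should cleave only the labile Me3Si ether and free the chelated 5-OH, the aryl tert-butyldimethylsilyl ether being retained.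

Step 6
Reactants: 16 4'-(tert-butyldimethylsilyloxy)-5-hydroxy-3,7-dimethoxyflavone; 17 1-bromo-3-methylbut-2-ene (prenyl bromide)
Product: 19 5-hydroxy-3,7-dimethoxy-4'-(3-methylbut-2-enyloxy)flavone (CNP0518751.0), via cesium phenoxide 18 (not isolated)
Conditions: CsF (1.5 equiv), 17 (1.1 equiv), DMF, 0 °C → rt
Reagents that add atoms: none
Why: Fluoride cleaves the aryl Si–O bond to give cesium phenoxide 18 exactly at O4', which is alkylated in situ by the allylic bromide (one-flask desilylation–Williamson etherification, SN2 at the primary carbon). The 5-OH is held in a hydrogen bond to C4=O, is less acidic and less nucleophilic, and with 1.1 equivalents of 17 should stay free; dimethylformamide favours O- over C-alkylation.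

## Compound list

1 | (4-bromophenoxy)(tert-butyl)dimethylsilane | CC(C)(C)[Si](C)(C)Oc1ccc(Br)cc1 | starting material
2 | N,2-dimethoxy-N-methylacetamide | COCC(=O)N(C)OC | starting material
3 | [4-(tert-butyldimethylsilyloxy)phenyl]magnesium bromide | CC(C)(C)[Si](C)(C)Oc1ccc([Mg]Br)cc1 | intermediate (not isolated)
4 | 1-[4-(tert-butyldimethylsilyloxy)phenyl]-2-methoxyethan-1-one | COCC(=O)c1ccc(O[Si](C)(C)C(C)(C)C)cc1 | intermediate
5 | (2E)-3-ethoxyprop-2-enoyl chloride | CCO/C=C/C(=O)Cl | starting material
6 | lithium (Z)-1-[4-(tert-butyldimethylsilyloxy)phenyl]-2-methoxyethen-1-olate | [Li]O/C(=C\OC)c1ccc(O[Si](C)(C)C(C)(C)C)cc1 | intermediate (not isolated)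
7 | (4E)-1-[4-(tert-butyldimethylsilyloxy)phenyl]-5-ethoxy-2-methoxypent-4-ene-1,3-dione (racemic at C2, readily enolised) | CCO/C=C/C(=O)C(OC)C(=O)c1ccc(O[Si](C)(C)C(C)(C)C)cc1 | intermediate (not isolated)
8 | 2-[4-(tert-butyldimethylsilyloxy)phenyl]-3-methoxy-4H-pyran-4-one | COc1c(-c2ccc(O[Si](C)(C)C(C)(C)C)cc2)occc1=O | intermediate
9 | 5-bromo-2-[4-(tert-butyldimethylsilyloxy)phenyl]-3-methoxy-4H-pyran-4-one | COc1c(-c2ccc(O[Si](C)(C)C(C)(C)C)cc2)occ(Br)c1=O | intermediate
10 | methyl (2E)-3-methoxybut-2-enoate | COC(=O)/C=C(\C)OC | starting material
11 | lithium (1Z)-1,3-dimethoxybuta-1,3-dien-1-olate | COC(=C)/C=C(\OC)O[Li] | intermediate (not isolated)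
12 | (1E)-1,3-dimethoxy-1-(trimethylsilyloxy)buta-1,3-diene | COC(=C)/C=C(\OC)O[Si](C)(C)C | intermediate
13 | 5-bromo-2-[4-(tert-butyldimethylsilyloxy)phenyl]-3-methoxy-4-(trimethylsilyloxy)pyrylium trifluoromethanesulfonate | COc1c(-c2ccc(O[Si](C)(C)C(C)(C)C)cc2)[o+]cc(Br)c1O[Si](C)(C)C.[O-]S(=O)(=O)C(F)(F)F | intermediate (not isolated)
14 | 4a-bromo-2-[4-(tert-butyldimethylsilyloxy)phenyl]-3,5,7-trimethoxy-5-(trimethylsilyloxy)-4a,5,8,8a-tetrahydro-4H-chromen-4-one (racemic, cis ring fusion with Br at C4a and H at C8a on the same face, both epimers at C5; one enantiomer drawn) | COC1=CC(OC)(O[Si](C)(C)C)[C@@]2(Br)C(=O)C(OC)=C(c3ccc(O[Si](C)(C)C(C)(C)C)cc3)O[C@H]2C1 | intermediate (not isolated)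
15 | 4'-(tert-butyldimethylsilyloxy)-3,7-dimethoxy-5-(trimethylsilyloxy)flavone | COc1cc(O[Si](C)(C)C)c2c(=O)c(OC)c(-c3ccc(O[Si](C)(C)C(C)(C)C)cc3)oc2c1 | intermediate (not isolated)
16 | 4'-(tert-butyldimethylsilyloxy)-5-hydroxy-3,7-dimethoxyflavone | COc1cc(O)c2c(=O)c(OC)c(-c3ccc(O[Si](C)(C)C(C)(C)C)cc3)oc2c1 | intermediate
17 | 1-bromo-3-methylbut-2-ene (prenyl bromide) | CC(C)=CCBr | starting material
18 | cesium 4-(5-hydroxy-3,7-dimethoxy-4-oxo-4H-chromen-2-yl)phenolate | COc1cc(O)c2c(=O)c(OC)c(-c3ccc([O-])cc3)oc2c1.[Cs+] | intermediate (not isolated)
19 | 5-hydroxy-3,7-dimethoxy-2-[4-(3-methylbut-2-enyloxy)phenyl]-4H-chromen-4-one | COc1cc(O)c2c(=O)c(OC)c(-c3ccc(OCC=C(C)C)cc3)oc2c1 | target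

## Step count and least certain steps

Total step count: 6. Longest linear sequence: 5 steps (steps 1, 2, 3, 5, 6); step 4 prepares the diene in a one-step side branch.

**Step 5 (key step).** What may go wrong:
- Insufficient reactivity: silylation of the carbonyl may not make C6 electrophilic enough, so that protodesilylation or oligomerisation of the diene wins.
- Interruption after the first bond: silyl transfer from the dioxocarbenium intermediate to triflate may outrun ring closure, after which dehydrobromination of the open Michael adduct removes the bromine before C4a–C5 has formed.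
- Incomplete aromatisation: bromine at C4a and hydrogen at C8a are syn across the cis ring fusion, so loss of HBr may be slow, and halophilic removal of bromine by the amine would leave ring A at the dihydro level.
- Loss of silanol instead of methanol from the mixed ketal, which would methylate O5.

Fallback (known chemistry, ring C closed last): the fallback sets out from 4. Its lithium enolate (LiN(SiMe3)2, THF, −78 °C) is C-acylated with commercial 2,4,6-trimethoxybenzoyl chloride to give 1-[4-(tert-butyldimethylsilyloxy)phenyl]-2-methoxy-3-(2,4,6-trimethoxyphenyl)propane-1,3-dione F1. BCl3 (CH2Cl2, −78 → 0 °C) cleaves one methyl ether ortho to the carbonyl by chelation to give 1-[4-(tert-butyldimethylsilyloxy)phenyl]-3-(2-hydroxy-4,6-dimethoxyphenyl)-2-methoxypropane-1,3-dione F2. Acid-catalysed cyclodehydration (TsOH, toluene, 80 °C, the closing stage of a Baker–Venkataraman flavone synthesis) gives 4'-(tert-butyldimethylsilyloxy)-3,5,7-trimethoxyflavone F3. A second chelation-controlled demethylation of the peri 5-OMe (BCl3, CH2Cl2, −78 → 0 °C) comes back to the route at 16.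

**Step 2.** What may go wrong: O-acylation or double acylation of the enolate, conjugate addition at the β-carbon of the acid chloride, and hydrolysis of the β-ethoxy enone before ring closure. Fallback: C4–C5 and C6 are introduced in separate events, setting out from 4. C-acetylation (LiN(SiMe3)2, THF, −78 °C, then acetyl chloride) should give 1-[4-(tert-butyldimethylsilyloxy)phenyl]-2-methoxybutane-1,3-dione F4. Condensation of its methyl ketone with N,N-dimethylformamide dimethyl acetal (toluene, 90 °C) should give (4E)-5-(dimethylamino)-1-[4-(tert-butyldimethylsilyloxy)phenyl]-2-methoxypent-4-ene-1,3-dione F5. CF3CO2H in CH2Cl2 then closes the ring with loss of dimethylamine and comes back to the route at 8.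

**Step 3.** What may go wrong: competing bromination of the silyloxyphenyl ring ortho to oxygen, or sluggish substitution at C5 that invites over-bromination. Fallback: addition–elimination in place of direct substitution, setting out from 8. Br2 (CH2Cl2, 0 °C) adds across C5=C6 to give trans-5,6-dibromo-2-[4-(tert-butyldimethylsilyloxy)phenyl]-3-methoxy-5,6-dihydro-4H-pyran-4-one F6. Et3N then removes the acidic C5 hydrogen and expels the anomeric C6 bromide, which comes back to the route at 9; this is the standard way to 3-bromochromones.

**Step 6.** What may go wrong: alkylation of the 5-oxygen or of a ring-A carbon once phenoxide and base are present together, and consumption of 17 by fluoride. Fallback: the two events are separated and the alkylation mechanism is changed, setting out from 16. Bu4NF buffered with acetic acid (THF, 0 °C) should give 4',5-dihydroxy-3,7-dimethoxyflavone F7. Mitsunobu etherification with 3-methylbut-2-en-1-ol (PPh3, diisopropyl azodicarboxylate, THF, 0 °C → rt) should engage only the more acidic, unchelated 4'-OH and comes back to the route at 19.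

## Further compounds

F1 | step 5 | 1-[4-(tert-butyldimethylsilyloxy)phenyl]-2-methoxy-3-(2,4,6-trimethoxyphenyl)propane-1,3-dione (racemic, enolisable) | COc1cc(OC)c(C(=O)C(OC)C(=O)c2ccc(O[Si](C)(C)C(C)(C)C)cc2)c(OC)c1
F2 | step 5 | 1-[4-(tert-butyldimethylsilyloxy)phenyl]-3-(2-hydroxy-4,6-dimethoxyphenyl)-2-methoxypropane-1,3-dione (racemic, enolisable) | COc1cc(O)c(C(=O)C(OC)C(=O)c2ccc(O[Si](C)(C)C(C)(C)C)cc2)c(OC)c1
F3 | step 5 | 4'-(tert-butyldimethylsilyloxy)-3,5,7-trimethoxyflavone | COc1cc(OC)c2c(=O)c(OC)c(-c3ccc(O[Si](C)(C)C(C)(C)C)cc3)oc2c1
F4 | step 2 | 1-[4-(tert-butyldimethylsilyloxy)phenyl]-2-methoxybutane-1,3-dione (racemic, enolisable) | COC(C(C)=O)C(=O)c1ccc(O[Si](C)(C)C(C)(C)C)cc1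
F5 | step 2 | (4E)-5-(dimethylamino)-1-[4-(tert-butyldimethylsilyloxy)phenyl]-2-methoxypent-4-ene-1,3-dione (racemic, enolisable) | COC(C(=O)/C=C/N(C)C)C(=O)c1ccc(O[Si](C)(C)C(C)(C)C)cc1
F6 | step 3 | trans-5,6-dibromo-2-[4-(tert-butyldimethylsilyloxy)phenyl]-3-methoxy-5,6-dihydro-4H-pyran-4-one (racemic; one enantiomer drawn) | COC1=C(c2ccc(O[Si](C)(C)C(C)(C)C)cc2)O[C@H](Br)[C@@H](Br)C1=O
F7 | step 6 | 4',5-dihydroxy-3,7-dimethoxyflavone | COc1cc(O)c2c(=O)c(OC)c(-c3ccc(O)cc3)oc2c1
A1 | alternative 1 | 4-hydroxy-6-[(3Z)-3-methoxy-4-[4-(3-methylbut-2-enyloxy)phenyl]-2-oxobut-3-en-1-yl]-2H-pyran-2-one | CO/C(C(=O)Cc1cc(O)cc(=O)o1)=C\c1ccc(OCC=C(C)C)cc1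
A2 | alternative 1 | methyl (8Z)-8-methoxy-9-[4-(3-methylbut-2-enyloxy)phenyl]-3,5,7-trioxonon-8-enoate | COC(=O)CC(=O)CC(=O)CC(=O)/C(OC)=C/c1ccc(OCC=C(C)C)cc1
A3 | alternative 1 | (2Z)-2-methoxy-3-[4-(3-methylbut-2-enyloxy)phenyl]-1-(2,4,6-trihydroxyphenyl)prop-2-en-1-one | CO/C(C(=O)c1c(O)cc(O)cc1O)=C\c1ccc(OCC=C(C)C)cc1
A4 | alternative 2 | 1-(2,6-difluoro-4-methoxyphenyl)-2-methoxy-3-[4-(3-methylbut-2-enyloxy)phenyl]propane-1,3-dione | COc1cc(F)c(C(=O)C(OC)C(=O)c2ccc(OCC=C(C)C)cc2)c(F)c1
A5 | alternative 2 | 5-fluoro-3,7-dimethoxy-4'-(3-methylbut-2-enyloxy)flavone | COc1cc(F)c2c(=O)c(OC)c(-c3ccc(OCC=C(C)C)cc3)oc2c1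
A6 | alternative 3 | (2E)-3-[4-(benzyloxy)phenyl]-3-(3,5-dimethoxyphenoxy)-2-methoxyprop-2-enoic acid | CO/C(C(=O)O)=C(/Oc1cc(OC)cc(OC)c1)c1ccc(OCc2ccccc2)cc1
A7 | alternative 3 | 4'-benzyloxy-3,5,7-trimethoxyflavone | COc1cc(OC)c2c(=O)c(OC)c(-c3ccc(OCc4ccccc4)cc3)oc2c1
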